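**Retrosynthetic overview**
1. Aryl ether C–O bond last: Mitsunobu coupling of a 2,3-epoxy alcohol with 7-hydroxy-8-methoxycoumarin (coumarin ring made separately by Pechmann condensation).
2. Oxirane ring: Sharpless asymmetric epoxidation of the (E)-trisubstituted allylic alcohol sets both epoxide centres by reagent control.
3. Lactone ring, carbinol centre and key C–C bond [CH(O)–CH2]: catalytic enantioselective carbonyl 2-(ethoxycarbonyl)allylation of a C6 β,γ-unsaturated aldehyde with ethyl 2-(bromomethyl)acrylate, then lactonisation.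
4. Aldehyde: from but-3-yn-1-ol by zirconium-catalysed carboalumination/acylation (E-olefin), reduction and silyl-group differentiation.
5. Ring order: coumarin (side branch) → α-methylene-γ-butyrolactone → oxirane.

Assumption: the ligand antipode for step 7 is the one that a Mosher-ester check on hydroxy ester 11 shows to give Si-face attack (R carbinol); 2-methoxyresorcinol and racemic malic acid are taken as commercial.

**Route**

Step 1
Reactants: 1 but-3-yn-1-ol
Product: 2 tert-butyl(but-3-yn-1-yloxy)dimethylsilane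
Conditions: TBSCl, imidazole, CH2Cl2, 0 °C → rt
Reagents that add atoms: tert-butyldimethylsilyl chloride, CC(C)(C)[Si](C)(C)Cl
Why: Imidazole-promoted silylation of a primary alcohol masks the oxygen for the organoaluminium step; no stereocentre is involved.

Step 2
Reactants: 2 tert-butyl(but-3-yn-1-yloxy)dimethylsilane
Product: 4 ethyl (E)-5-(tert-butyldimethylsilyloxy)-3-methylpent-2-enoate, via alkenyldimethylalane 3 (not isolated)
Conditions: Me3Al (2.5 equiv), Cp2ZrCl2 (0.25 equiv), CH2Cl2, 0 °C → rt, 16 h; then ClCO2Et, 0 °C → rt; aq. HCl work-up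
Reagents that add atoms: trimethylaluminium, C[Al](C)C; ethyl chloroformate, CCOC(=O)Cl
Why: Negishi zirconium-catalysed carboalumination adds Me–Al syn across the terminal alkyne with methyl on the internal carbon, and the alkenylalane is acylated with retention, so the E-trisubstituted enoate results.

Step 3
Reactants: 4 ethyl (E)-5-(tert-butyldimethylsilyloxy)-3-methylpent-2-enoate
Product: 5 (E)-5-(tert-butyldimethylsilyloxy)-3-methylpent-2-en-1-ol
Conditions: i-Bu2AlH (2.3 equiv), CH2Cl2, −78 → −20 °C; aq. potassium sodium tartrate work-up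
Reagents that add atoms: none
Why: DIBAL-H 1,2-reduction of the enoate gives the allylic alcohol without touching the olefin geometry or the silyl ether.

Step 4
Reactants: 5 (E)-5-(tert-butyldimethylsilyloxy)-3-methylpent-2-en-1-ol
Product: 6 (E)-1-(tert-butyldiphenylsilyloxy)-5-(tert-butyldimethylsilyloxy)-3-methylpent-2-ene
Conditions: TBDPSCl, imidazole, CH2Cl2, rt
Reagents that add atoms: tert-butyldiphenylsilyl chloride, CC(C)(C)[Si](Cl)(c1ccccc1)c1ccccc1
Why: Silylation places the acid-robust TBDPS group on the allylic oxygen so that the two primary oxygens can be told apart.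

Step 5
Reactants: 6 (E)-1-(tert-butyldiphenylsilyloxy)-5-(tert-butyldimethylsilyloxy)-3-methylpent-2-ene
Product: 7 (E)-5-(tert-butyldiphenylsilyloxy)-3-methylpent-3-en-1-ol
Conditions: CSA (10 mol %), MeOH/CH2Cl2 (1:1), 0 °C
Reagents that add atoms: none
Why: Acid-catalysed methanolysis (selective desilylation) cleaves the primary TBS ether far faster than the TBDPS ether.

Step 6
Reactants: 7 (E)-5-(tert-butyldiphenylsilyloxy)-3-methylpent-3-en-1-ol
Product: 8 (E)-5-(tert-butyldiphenylsilyloxy)-3-methylpent-3-enal
Conditions: Dess–Martin periodinane, NaHCO3, CH2Cl2, 0 °C → rt; filtered and used crude at once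
Reagents that add atoms: none
Why: Buffered Dess–Martin oxidation is fast and near neutral, so the β,γ-unsaturated aldehyde forms without migration of the double bond into conjugation.

Step 7
Reactants: 8 (E)-5-(tert-butyldiphenylsilyloxy)-3-methylpent-3-enal; 9 ethyl 2-(bromomethyl)acrylate
Product: 12 (R)-5-[(E)-4-(tert-butyldiphenylsilyloxy)-2-methylbut-2-en-1-yl]-3-methylenedihydrofuran-2(3H)-one, via trimethylsilyl ether 10 (not isolated), via hydroxy ester 11 (not isolated)
Conditions: CrCl2 (10 mol %), single-enantiomer Nakada-type ligand 1,8-bis(4-isopropyl-4,5-dihydrooxazol-2-yl)-3,6-diphenyl-9H-carbazole (12 mol %), i-Pr2NEt (30 mol %), Mn powder (2 equiv), TMSCl (1.5 equiv), THF, rt; then TsOH·H2O (0.2 equiv), CH2Cl2, rt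
Reagents that add atoms: none
Why: In this catalytic asymmetric Nozaki–Hiyama–Kishi-type carbonyl 2-(alkoxycarbonyl)allylation, the allylchromium species made from 9 by divalent chromium (recycled by Mn) adds through a closed six-membered transition state to the Si face of 8 inside the chiral ligand pocket, setting the R carbinol centre (about 90–95% ee expected), and acid then removes the TMS group and closes the α-methylene-γ-butyrolactone.

Step 8
Reactants: 12 (R)-5-[(E)-4-(tert-butyldiphenylsilyloxy)-2-methylbut-2-en-1-yl]-3-methylenedihydrofuran-2(3H)-one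
Product: 13 (R)-5-[(E)-4-hydroxy-2-methylbut-2-en-1-yl]-3-methylenedihydrofuran-2(3H)-one
Conditions: HF·pyridine, pyridine, THF, 0 °C → rt
Reagents that add atoms: none
Why: Buffered fluoride desilylation frees the allylic alcohol under weakly acidic conditions that leave the methylene lactone and the stereocentre untouched.

Step 9
Reactants: 13 (R)-5-[(E)-4-hydroxy-2-methylbut-2-en-1-yl]-3-methylenedihydrofuran-2(3H)-one
Product: 14 (S)-5-{[(2R,3R)-3-(hydroxymethyl)-2-methyloxiran-2-yl]methyl}-3-methylenedihydrofuran-2(3H)-one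
Conditions: Ti(OiPr)4 (10 mol %), D-(−)-DIPT (12 mol %), t-BuOOH (2 equiv, in decane), 4 Å molecular sieves, CH2Cl2, −20 °C
Reagents that add atoms: tert-butyl hydroperoxide, CC(C)(C)OO
Why: Sharpless asymmetric epoxidation of the E-allylic alcohol with D-(−)-tartrate (the mirror image of the L-(+)-tartrate/geraniol case that gives the 2S,3S epoxide) delivers the (2R,3R)-oxirane by reagent control while the electron-poor methylene lactone is inert; the lactone descriptor changes from R to S only through CIP priorities, and stereoisomers from imperfect selectivity in steps 7 and 9 are now diastereomers removable by chromatography.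

Step 10
Reactants: 15 2-methoxybenzene-1,3-diol; 16 DL-malic acid
Product: 18 7-hydroxy-8-methoxy-2H-chromen-2-one, via 3-oxopropanoic acid 17 (not isolated)
Conditions: conc. H2SO4, 100–110 °C, 2 h; poured onto ice
Reagents that add atoms: none
Why: In this von Pechmann coumarin synthesis malic acid loses CO and water to give formylacetic acid, which attacks the only activated ring position (ortho to one OH, para to the other) and lactonises onto the adjacent OH, placing OMe at C8 and the free OH at C7.

Step 11
Reactants: 14 (S)-5-{[(2R,3R)-3-(hydroxymethyl)-2-methyloxiran-2-yl]methyl}-3-methylenedihydrofuran-2(3H)-one; 18 7-hydroxy-8-methoxy-2H-chromen-2-one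
Product: 19 7-{[(2R,3R)-3-methyl-3-{[(S)-4-methylene-5-oxotetrahydrofuran-2-yl]methyl}oxiran-2-yl]methoxy}-8-methoxy-2H-chromen-2-one
Conditions: PPh3, DIAD (premixed at 0 °C), THF, 0 °C → rt
Reagents that add atoms: none
Why: Mitsunobu etherification of the primary epoxy alcohol with the acidic phenol (pKa about 8) forms the aryl ether at CH2 under neutral conditions, so no stereocentre is touched and the epoxide and methylene lactone survive.

**Compound list**
1 | but-3-yn-1-ol | C#CCCO | starting material
2 | tert-butyl(but-3-yn-1-yloxy)dimethylsilane | C#CCCO[Si](C)(C)C(C)(C)C | intermediate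
3 | (E)-[4-(tert-butyldimethylsilyloxy)-2-methylbut-1-en-1-yl]dimethylalane | C[Al](C)/C=C(\C)CCO[Si](C)(C)C(C)(C)C | intermediate
4 | ethyl (E)-5-(tert-butyldimethylsilyloxy)-3-methylpent-2-enoate | CCOC(=O)/C=C(\C)CCO[Si](C)(C)C(C)(C)C | intermediate
5 | (E)-5-(tert-butyldimethylsilyloxy)-3-methylpent-2-en-1-ol | OC/C=C(\C)CCO[Si](C)(C)C(C)(C)C | intermediate
6 | (E)-1-(tert-butyldiphenylsilyloxy)-5-(tert-butyldimethylsilyloxy)-3-methylpent-2-ene | CC(C)(C)[Si](c1ccccc1)(c1ccccc1)OC/C=C(\C)CCO[Si](C)(C)C(C)(C)C | intermediate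
7 | (E)-5-(tert-butyldiphenylsilyloxy)-3-methylpent-3-en-1-ol | CC(C)(C)[Si](c1ccccc1)(c1ccccc1)OC/C=C(\C)CCO | intermediate
8 | (E)-5-(tert-butyldiphenylsilyloxy)-3-methylpent-3-enal | CC(C)(C)[Si](c1ccccc1)(c1ccccc1)OC/C=C(\C)CC=O | intermediate
9 | ethyl 2-(bromomethyl)acrylate | C=C(CBr)C(=O)OCC | starting material
10 | ethyl (R,E)-8-(tert-butyldiphenylsilyloxy)-6-methyl-2-methylene-4-(trimethylsilyloxy)oct-6-enoate | C=C(C[C@@H](C/C(C)=C/CO[Si](c1ccccc1)(c1ccccc1)C(C)(C)C)O[Si](C)(C)C)C(=O)OCC | intermediate
11 | ethyl (R,E)-8-(tert-butyldiphenylsilyloxy)-4-hydroxy-6-methyl-2-methyleneoct-6-enoate | C=C(C[C@@H](C/C(C)=C/CO[Si](c1ccccc1)(c1ccccc1)C(C)(C)C)O)C(=O)OCC | intermediate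
12 | (R)-5-[(E)-4-(tert-butyldiphenylsilyloxy)-2-methylbut-2-en-1-yl]-3-methylenedihydrofuran-2(3H)-one | C=C1C[C@@H](C/C(C)=C/CO[Si](c2ccccc2)(c2ccccc2)C(C)(C)C)OC1=O | intermediate
13 | (R)-5-[(E)-4-hydroxy-2-methylbut-2-en-1-yl]-3-methylenedihydrofuran-2(3H)-one | C=C1C[C@@H](C/C(C)=C/CO)OC1=O | intermediate
14 | (S)-5-{[(2R,3R)-3-(hydroxymethyl)-2-methyloxiran-2-yl]methyl}-3-methylenedihydrofuran-2(3H)-one | C=C1C[C@@H](C[C@@]2(C)O[C@@H]2CO)OC1=O | intermediate
15 | 2-methoxybenzene-1,3-diol | COc1c(O)cccc1O | starting material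
16 | DL-malic acid | OC(CC(=O)O)C(=O)O | starting material
17 | 3-oxopropanoic acid | O=CCC(=O)O | intermediate
18 | 7-hydroxy-8-methoxy-2H-chromen-2-one | COc1c(O)ccc2ccc(=O)oc12 | intermediate
19 | 7-{[(2R,3R)-3-methyl-3-{[(S)-4-methylene-5-oxotetrahydrofuran-2-yl]methyl}oxiran-2-yl]methoxy}-8-methoxy-2H-chromen-2-one | C=C1C[C@@H](C[C@@]2(C)O[C@@H]2COc2ccc3ccc(=O)oc3c2OC)OC1=O | target

**Totals**
Total step count: 11. Longest linear sequence: 10 steps (steps 1–9 and 11); the coumarin branch is 1 step.

**Steps most likely to fail, with fallbacks**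

Step 6 (labile β,γ-unsaturated aldehyde 8). If 8 isomerises to the conjugated enal or degrades, the free aldehyde is avoided altogether. Acrylate 9 is converted with KOAc (DMF, rt) into ethyl 2-(acetoxymethyl)acrylate F1. Alcohol 7 is then coupled with it at the alcohol oxidation level by iridium-catalysed transfer-hydrogenative carbonyl 2-(alkoxycarbonyl)allylation ([Ir(cod)Cl]2, chiral bisphosphine such as SEGPHOS or TMBTP in the antipode for Si-face addition, 4-cyano-3-nitrobenzoic acid, Cs2CO3, THF, 60 °C). The aldehyde exists only transiently on the metal, hydroxy ester 11 is formed, and acid lactonisation as in step 7 rejoins the route at 12.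

Step 7 (enantioselective chromium allylation). If yield or ee is inadequate, the fallback sets out from aldehyde 8 with a stoichiometric chiral-boron 2-bromoallylation. The B-(2-bromoallyl)diazaborolidine is generated from tributyl(2-bromoallyl)stannane and Corey's 2-bromo-4,5-diphenyl-1,3-ditosyl-1,3,2-diazaborolidine (CH2Cl2, −78 °C, antipode for Si-face attack). It gives (R,E)-2-bromo-8-(tert-butyldiphenylsilyloxy)-6-methylocta-1,6-dien-4-ol F2. Palladium-catalysed carbonylative lactonisation of the vinyl bromide onto the hydroxyl (Pd(PPh3)4 5 mol %, CO 1–3 atm, K2CO3, THF, 60 °C) then builds the methylene lactone and returns to 12.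

Step 11 (Mitsunobu in the presence of the methylene lactone and epoxide). If phosphine addition to the Michael acceptor or poor conversion intervenes, the fallback sets out from epoxy alcohol 14. TsCl, Et3N and catalytic DMAP (CH2Cl2, 0 °C) give [(2R,3R)-3-methyl-3-{[(S)-4-methylene-5-oxotetrahydrofuran-2-yl]methyl}oxiran-2-yl]methyl 4-methylbenzenesulfonate F3. Williamson SN2 displacement at the primary carbon by the caesium phenoxide of 18 (Cs2CO3, DMF, rt) delivers 19 without any phosphine.

Further compounds
F1 | step 6 | ethyl 2-(acetoxymethyl)acrylate | C=C(COC(C)=O)C(=O)OCC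
F2 | step 7 | (R,E)-2-bromo-8-(tert-butyldiphenylsilyloxy)-6-methylocta-1,6-dien-4-ol | C=C(Br)C[C@@H](C/C(C)=C/CO[Si](c1ccccc1)(c1ccccc1)C(C)(C)C)O
F3 | step 11 | [(2R,3R)-3-methyl-3-{[(S)-4-methylene-5-oxotetrahydrofuran-2-yl]methyl}oxiran-2-yl]methyl 4-methylbenzenesulfonate | C=C1C[C@@H](C[C@@]2(C)O[C@@H]2COS(=O)(=O)c2ccc(C)cc2)OC1=O
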